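**Strategy.** Ring A is disconnected at C3–C4: the cyclohexene carboxylic acid is traced back to a δ-lactone in which the C19 carboxyl is esterified by an allylic C1 carbinol on a preformed ring B. One Ireland–Claisen rearrangement of its silyl ketene acetal closes ring A, makes quaternary C4 and frees the C19 acid cis to C20, leaving a C1=C2 alkene for the 2β-hydroxyl. The step exploits the 1,3-relationship of quaternary C4 and C10 across ring A and the cis C19/C20 pair of the 19,20-lactone. The precursor is a vinyl lactone trans-fused to a cyclopentane carrying the masked C8 ketone, the C7 oxygen and C20 as a methyl ester.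

Key step: step 11

**Conventions and assumptions.**
- Gibberellin numbering is used for every intermediate. β is the face of ring B that bears H-5; α is the opposite face.
- C4 is carried as an epimer mixture (no descriptor in the SMILES) until step 11, where it becomes trigonal. Aldol adduct 24 and alkylidene ketone 26 are likewise taken on as isomer mixtures, because C9 and C11 are reset in step 19.
- C20 is carried as a methyl ester through the key step. It cannot enolise (C10 is quaternary) and needs no protection. After the rearrangement it is the only ester beside the free C19 acid, so hydride reduction and acidification give the 19,20-lactone directly.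
- The facial sense of the chiral boron catalysts in steps 3 and 9 is assigned by analogy with the usual binding models; the mirror-image catalyst would be used if the analogy proved wrong.

**Route**

Step 1
Reactants: 1 dimethyl cyclopent-3-ene-1,1-dicarboxylate
Product: 2 dimethyl 4-oxocyclopent-2-ene-1,1-dicarboxylate
Conditions: Rh2(cap)4 (dirhodium tetracaprolactamate, 1 mol %), t-BuOOH (70% aq.), K2CO3 (0.5 equiv), CH2Cl2, rt
Reagents that add atoms: tert-butyl hydroperoxide, CC(C)(C)OO
Why: Dirhodium-catalysed peroxyl-radical allylic oxidation of a cycloalkene to the enone: hydrogen abstraction at either of the two equivalent allylic CH2 groups gives an allyl radical that is captured at the terminus remote from the quaternary diester carbon, so the alkene moves next to C10 and a single enone (C8=O, C5=C6) should result.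

Step 2
Reactants: 3 methyl propanoate
Product: 4 1-methoxy-1-(trimethylsilyloxy)prop-1-ene (E/Z mixture)
Conditions: LiN(iPr)2, THF, −78 °C; Me3SiCl; distillation
Reagents that add atoms: chlorotrimethylsilane, C[Si](C)(C)Cl
Why: Kinetic ester enolisation and O-silylation give the silyl ketene acetal for the Mukaiyama–Michael step; its geometry is irrelevant because C4 is planarised later.

Step 3
Reactants: 2 dimethyl 4-oxocyclopent-2-ene-1,1-dicarboxylate; 4 1-methoxy-1-(trimethylsilyloxy)prop-1-ene
Product: 5 dimethyl (2R)-2-(1-methoxy-1-oxopropan-2-yl)-4-(trimethylsilyloxy)cyclopent-3-ene-1,1-dicarboxylate (5β-H; C4 epimers)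
Conditions: N-protonated (R)-3,3-diphenyl-1-(o-tolyl)pyrrolo[1,2-c][1,3,2]oxazaborolidine triflimide (20 mol %), Ph3PO (25 mol %), toluene, −20 °C; non-aqueous work-up
Reagents that add atoms: none
Why: Catalytic enantioselective Mukaiyama–Michael addition to a cyclic enone; the chiral boron Lewis acid binds the C8 carbonyl and exposes one face of C5, so C5 is set by the catalyst, and silyl transfer leaves the C6=C8 enol ether regiodefined.

Step 4
Reactants: 5 silyl enol ether
Product: 6 dimethyl 3-(hydroxymethyl)-2-(1-methoxy-1-oxopropan-2-yl)-4-oxocyclopentane-1,1-dicarboxylate (5β-H; 6α-H; C4 epimers)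
Conditions: 37% aq. HCHO, Yb(OTf)3 (10 mol %), THF, rt
Reagents that add atoms: formaldehyde, C=O
Why: Lanthanide-triflate-catalysed Mukaiyama aldol hydroxymethylation at C6 of the enol ether; formaldehyde enters anti to the C5 side chain, giving the 5,6-trans ketone, which is also the thermodynamic epimer.

Step 5
Reactants: 6 hydroxymethyl ketone
Product: 7 7-O-tert-butyldiphenylsilyl ether of 6
Conditions: t-BuPh2SiCl, imidazole, DMF, rt
Reagents that add atoms: tert-butyl(chloro)diphenylsilane, CC(C)(C)[Si](Cl)(c1ccccc1)c1ccccc1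
Why: Standard silylation of the primary alcohol, carried out at once so that the hydroxy ester cannot lactonise; the acid-stable silyl group is chosen to survive the acidic steps 15 and 20.

Step 6
Reactants: 7 silyloxy ketone
Product: 8 C8 ethylene ketal of 7
Conditions: (Me3SiOCH2)2, Me3SiOTf (5 mol %), CH2Cl2, −78 → −20 °C
Reagents that add atoms: 1,2-bis(trimethylsilyloxy)ethane, C[Si](C)(C)OCCO[Si](C)(C)C
Why: Aprotic ketalisation with the bis-silyl glycol ether avoids water and protic acid, so the β-silyloxy ketone should neither eliminate nor epimerise.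

Step 7
Reactants: 8 ketal triester
Product: 9 half-acid of 8 (10β-CO2H trans to the C5 side chain; 10α-CO2Me)
Conditions: LiOH·H2O (1.1 equiv), THF–MeOH–H2O, 0 °C → rt; 1 M HCl to pH 3 at 0 °C
Reagents that add atoms: lithium hydroxide, [Li+].[OH-]
Why: Selective monosaponification of a geminal diester: the malonate is more electrophilic than the isolated hindered C19 ester, and the ester trans to the vicinal C5 side chain is the accessible one, which sets C10 (β-carboxyl becomes C1, α-ester stays as C20).

Step 8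
Reactants: 9 half-acid
Product: 11 10β-acryloyl compound (C1 vinyl ketone; 10α-CO2Me), via acid chloride 10 (not isolated)
Conditions: 1-chloro-N,N,2-trimethylprop-1-en-1-amine, CH2Cl2, 0 °C → rt; then tributyl(vinyl)stannane, Pd(PPh3)4 (5 mol %), toluene, 60 °C
Reagents that add atoms: tributyl(vinyl)stannane, C=C[Sn](CCCC)(CCCC)CCCC
Why: Neutral acid chloride formation followed by Stille acylation gives the vinyl ketone; quaternary C10 excludes ketene formation, and the ketal and silyl ether are not exposed to HCl.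

Step 9
Reactants: 11 vinyl ketone
Product: 12 (1S)-allylic alcohol (1-hydroxy-1-vinyl; 10α-CO2Me)
Conditions: (R)-Me-CBS oxazaborolidine (0.5 equiv), catecholborane, toluene, −78 °C; MeOH, pH 7 buffer
Reagents that add atoms: none
Why: CBS reduction of the enone carbonyl under reagent control; quaternary C10 acts as the large group and vinyl as the small one, so the (R)-catalyst should give the (1S)-carbinol that places the vinyl group trans to C20 in the lactone, the substrate itself offering little facial bias.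

Step 10
Reactants: 12 allylic alcohol
Product: 13 (1S)-1-vinyl δ-lactone (C19–O–C1) trans-fused to ring B (1β-vinyl; 10α-CO2Me; 5β-H; 7-OTBDPS; C8 ketal; C4 epimers)
Conditions: PPTS (0.2 equiv), toluene, 5 Å molecular sieves, 90 °C
Reagents that add atoms: none
Why: Acid-catalysed lactonisation of a δ-hydroxy ester driven by trapping of methanol; only the C19 ester can form a six-membered ring with O-1 (the C20 ester would give a β-lactone), and the non-basic medium avoids retro-aldol cleavage of the β-hydroxy ester.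

Step 11
Reactants: 13 vinyl lactone
Product: 16 ring A cyclohex-1-ene 19-oic acid 20-methyl ester (4α-CO2H; 4β-CH3; 10α-CO2Me; 7-OTBDPS; C8 ketal), via silyl ketene acetal 14 (not isolated), via silyl ester 15 (not isolated)
Conditions: KN(SiMe3)2 (1.5 equiv), t-BuMe2SiCl (2 equiv), THF, −78 → 0 °C; toluene, 110 °C (sealed); then K2CO3, MeOH–H2O, rt, work-up at pH 4
Reagents that add atoms: none
Why: The base removes the only acidic proton (H-4; the C20 ester sits on quaternary C10) and silylation in the flask gives the endocyclic ketene acetal 14, whose O–C1–C2=C3 allyl unit and C4=C19 enol unit undergo a concerted, suprafacial [3,3] shift, the known Ireland–Claisen rearrangement of alkenyl lactone silyl ketene acetals to cycloalkene carboxylic acids. Ring A (C1=C2–C3–C4–C5–C10) is closed by the new C3–C4 bond as O–C1 breaks, the two-atom C5–C10 tether between the reacting termini forcing the boat, bicyclo[2.2.2]octane-like transition state. The one new stereocentre, quaternary C4, is controlled by C1: the 1β-vinyl group, axial in the reacting conformer, can reach C4 only on the β face of the lactone, so C3 bonds there and C19 ends on the α face of ring A, cis to C20, with C18 β. The selectivity needed is this face selectivity together with site-selective enolisation; it is secured by the (1S) configuration from step 9 and by the ring-fixed ketene acetal geometry, and both C4 epimers of 13 converge on 14. Carbonate hydrolysis of silyl ester 15 frees the C19 acid without touching the hindered C20 methyl ester.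

Step 12
Reactants: 16 acid ester
Product: 18 Δ1-19,20-lactone (C20H2–O–C19=O bridge on the α face of ring A; 7-OTBDPS; C8 ketal), via hydroxy acid 17 (not isolated)
Conditions: LiBHEt3 (4 equiv), THF, 0 °C → rt; 1 M HCl work-up at 0 °C; then PPTS (cat.), CH2Cl2, rt
Reagents that add atoms: none
Why: Triethylborohydride reduces the hindered methyl ester but not the lithium carboxylate, and the resulting 20-alcohol and 19-acid, 1,3-diaxial on ring A, close the δ-lactone on acidification (ester reduction then lactonisation).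

Step 13
Reactants: 18 alkene lactone
Product: 19 2β-alcohol of the saturated ring A lactone
Conditions: 9-BBN, THF, rt → 60 °C; then 30% H2O2, aq. NaOAc, 0 → 40 °C
Reagents that add atoms: hydrogen peroxide, OO
Why: Hydroboration–oxidation: boron goes to C2, the alkene carbon remote from quaternary C10, and from the β face because the α face of ring A is roofed by the lactone bridge; oxidation with retention gives the equatorial 2β-hydroxyl.

Step 14
Reactants: 19 2β-alcohol
Product: 20 2β-O-triisopropylsilyl ether of 19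
Conditions: iPr3SiOTf, 2,6-lutidine, CH2Cl2, 0 °C
Reagents that add atoms: triisopropylsilyl trifluoromethanesulfonate, CC(C)[Si](OS(=O)(=O)C(F)(F)F)(C(C)C)C(C)C
Why: Silylation of the unhindered secondary alcohol with an acid-stable, fluoride-labile group that survives steps 15–22.

Step 15
Reactants: 20 ketal
Product: 21 C8 ketone (ring B cyclopentanone; 2-OTIPS; 7-OTBDPS; 19,20-lactone)
Conditions: PPTS, acetone–H2O (10:1), 55 °C
Reagents that add atoms: water, O
Why: Mild acid hydrolysis of the dioxolane; the bulky silyl ethers and the lactone tolerate PPTS, and the 5,6-trans ketone is the stable epimer.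

Step 16
Reactants: 22 ethyl 2-(2-methyl-1,3-dioxolan-2-yl)acetate
Product: 23 2-(2-methyl-1,3-dioxolan-2-yl)acetaldehyde
Conditions: iBu2AlH (1.05 equiv), CH2Cl2, −78 °C; aq. potassium sodium tartrate
Reagents that add atoms: none
Why: Partial reduction of an ester to the aldehyde through the aluminium hemiacetal that is stable at −78 °C; this supplies C11–C14 with C13 masked.

Step 17
Reactants: 21 C8 ketone; 23 2-(2-methyl-1,3-dioxolan-2-yl)acetaldehyde
Product: 24 aldol adduct (new C9–C11 bond; C11 carbinol; diastereomer mixture)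
Conditions: LiN(iPr)2 (1.1 equiv), THF, −78 °C; then 23; AcOH quench at −78 °C
Reagents that add atoms: none
Why: Directed aldol addition of the kinetic enolate; deprotonation should occur at the C9 methylene and not at the C6 methine, whose α-hydrogen lies 1,3-syn to the angular C20 methylene, so the β-silyloxy group is not put at risk.

Step 18
Reactants: 24 aldol adduct
Product: 26 9(11)-alkylidene ketone (exocyclic enone; E/Z mixture), via mesylate 25 (not isolated)
Conditions: MeSO2Cl, Et3N, CH2Cl2, 0 °C; then DBU, 0 °C → rt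
Reagents that add atoms: none
Why: Mesylation and E1cB elimination give the 2-alkylidene ketone; the mesylate leaves far faster than the C7 silyloxy group, so short exposure to base at low temperature should spare C6.

Step 19
Reactants: 26 alkylidene ketone
Product: 27 9β-H ketone carrying the 3,3-(ethylenedioxy)butyl chain on C9α
Conditions: H2 (1 atm), 10% Pd/C, EtOAc, rt
Reagents that add atoms: none
Why: Heterogeneous hydrogenation of the exocyclic enone C=C; hydrogen is delivered syn from the β face, anti to the axial C20 methylene on C10 (the bias that governs 17(20)-ene hydrogenation in steroids), so H-9 becomes β and C11 α, which is also the pseudo-equatorial, more stable epimer.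

Step 20
Reactants: 27 ketal ketone
Product: 29 ring C enone (8(14)-en-13-one; 9β-H), via diketone 28 (not isolated)
Conditions: PPTS, acetone–H2O, 55 °C; then TsOH·H2O (0.2 equiv), toluene, 4 Å molecular sieves, 80 °C
Reagents that add atoms: water, O
Why: Ketal hydrolysis and acid-catalysed intramolecular aldol condensation of the 1,5-diketone (Robinson-type ring closure) form ring C; acid is used instead of base to protect the β-silyloxy ketone, and C9 stays in its stable configuration.

Step 21
Reactants: 29 ring C enone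
Product: 30 8β-propargyl 13-ketone (cis-fused rings B and C)
Conditions: TiCl4 (2 equiv), tributyl(propa-1,2-dienyl)stannane (2 equiv), CH2Cl2, −78 °C; aq. NaHCO3
Reagents that add atoms: tributyl(propa-1,2-dienyl)stannane, C=C=C[Sn](CCCC)(CCCC)CCCC
Why: Lewis-acid-mediated conjugate propargylation by SE2' transfer from the allenylstannane (Sakurai-type addition); the nucleophile should add to C8 trans to the C9–C10 bond, the usual sense for a 4-substituted cyclohexenone, which is the β face, cis to H-9 and anti to axial C20, and sets the quaternary centre of the cis-fused hydrindanone.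

Step 22
Reactants: 30 propargyl ketone
Product: 31 2-O-TIPS 7-O-TBDPS ether of the tetracyclic 13-hydroxy-16-methylene 7-ol
Conditions: SmI2 (4 equiv), HMPA, t-BuOH, THF, 0 °C → rt
Reagents that add atoms: none
Why: SmI2 ketyl–alkyne reductive cyclisation (5-exo-dig); the C13 ketyl can reach C16 only across the β face where the propargyl arm sits, so the bridgehead carbinol is fixed by geometry, and the vinyl radical is reduced and protonated to the exocyclic methylene.

Step 23
Reactants: 31 bis-silyl ether
Product: 32 2β,7,13-triol (7-alcohol corresponding to the target)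
Conditions: Bu4NF (4 equiv), THF, rt → 45 °C
Reagents that add atoms: none
Why: Fluoride cleaves both silyl ethers in one operation; the lactone and the tertiary allylic alcohol are inert to it.

Step 24
Reactants: 32 triol
Product: 34 target gibberellin (2β,13-dihydroxy-16-methylene 7-oic acid with the 19,20-δ-lactone), via aldehyde 33 (not isolated)
Conditions: TEMPO (0.2 equiv), PhI(OAc)2 (2.5 equiv), MeCN–pH 7 buffer (1:1), rt; work-up at pH 3
Reagents that add atoms: water, O
Why: Oxoammonium (TEMPO) oxidation takes only the primary C7 alcohol through the aldehyde hydrate to the acid; the secondary 2β-hydroxyl, the tertiary 13-hydroxyl and the 1,1-disubstituted alkene should be left untouched, and C6 is not exposed to base.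

**Compound list**

1 | dimethyl cyclopent-3-ene-1,1-dicarboxylate | COC(=O)C1(C(=O)OC)CC=CC1 | starting material
2 | dimethyl 4-oxocyclopent-2-ene-1,1-dicarboxylate | COC(=O)C1(C(=O)OC)C=CC(=O)C1 | intermediate
3 | methyl propanoate | CCC(=O)OC | starting material
4 | 1-methoxy-1-(trimethylsilyloxy)prop-1-ene (E/Z) | CC=C(OC)O[Si](C)(C)C | intermediate
5 | Michael adduct as trimethylsilyl enol ether (5β-H; C4 epimers) | COC(=O)C(C)[C@H]1C=C(O[Si](C)(C)C)CC1(C(=O)OC)C(=O)OC | intermediate
6 | 6-(hydroxymethyl) C8 ketone triester (5β-H, 6α-H) | COC(=O)C(C)[C@H]1[C@H](CO)C(=O)CC1(C(=O)OC)C(=O)OC | intermediate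
7 | 7-O-TBDPS ether of 6 | COC(=O)C(C)[C@H]1[C@H](CO[Si](c2ccccc2)(c2ccccc2)C(C)(C)C)C(=O)CC1(C(=O)OC)C(=O)OC | intermediate
8 | C8 ethylene ketal of 7 | COC(=O)C(C)[C@H]1[C@H](CO[Si](c2ccccc2)(c2ccccc2)C(C)(C)C)C2(OCCO2)CC1(C(=O)OC)C(=O)OC | intermediate
9 | half-acid (10β-CO2H, 10α-CO2Me) | COC(=O)C(C)[C@H]1[C@H](CO[Si](c2ccccc2)(c2ccccc2)C(C)(C)C)C2(OCCO2)C[C@@]1(C(=O)O)C(=O)OC | intermediate
10 | 10β-acid chloride | COC(=O)C(C)[C@H]1[C@H](CO[Si](c2ccccc2)(c2ccccc2)C(C)(C)C)C2(OCCO2)C[C@@]1(C(=O)Cl)C(=O)OC | intermediate (not isolated)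
11 | C1 vinyl ketone | COC(=O)C(C)[C@H]1[C@H](CO[Si](c2ccccc2)(c2ccccc2)C(C)(C)C)C2(OCCO2)C[C@@]1(C(=O)C=C)C(=O)OC | intermediate
12 | (1S)-allylic alcohol | COC(=O)C(C)[C@H]1[C@H](CO[Si](c2ccccc2)(c2ccccc2)C(C)(C)C)C2(OCCO2)C[C@@]1([C@@H](O)C=C)C(=O)OC | intermediate
13 | (1S)-1-vinyl δ-lactone, trans-fused to ring B (key-step precursor) | C=C[C@@H]1OC(=O)C(C)[C@H]2[C@H](CO[Si](c3ccccc3)(c3ccccc3)C(C)(C)C)C3(OCCO3)C[C@]12C(=O)OC | intermediate
14 | endocyclic tert-butyldimethylsilyl ketene acetal of 13 | C=C[C@@H]1OC(O[Si](C)(C)C(C)(C)C)=C(C)[C@H]2[C@H](CO[Si](c3ccccc3)(c3ccccc3)C(C)(C)C)C3(OCCO3)C[C@]12C(=O)OC | intermediate (not isolated)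
15 | tert-butyldimethylsilyl ester of 16 | CC(C)(C)[Si](C)(C)OC(=O)[C@](C)(CC=C1)[C@H]2[C@H](CO[Si](c3ccccc3)(c3ccccc3)C(C)(C)C)C3(OCCO3)C[C@]12C(=O)OC | intermediate (not isolated)
16 | ring A cyclohex-1-ene 19-oic acid 20-methyl ester (key-step product) | OC(=O)[C@](C)(CC=C1)[C@H]2[C@H](CO[Si](c3ccccc3)(c3ccccc3)C(C)(C)C)C3(OCCO3)C[C@]12C(=O)OC | intermediate
17 | 20-hydroxy 19-acid | OC(=O)[C@](C)(CC=C1)[C@H]2[C@H](CO[Si](c3ccccc3)(c3ccccc3)C(C)(C)C)C3(OCCO3)C[C@]12CO | intermediate (not isolated)
18 | Δ1-19,20-lactone | O=C4[C@](C)(CC=C1)[C@H]2[C@H](CO[Si](c3ccccc3)(c3ccccc3)C(C)(C)C)C3(OCCO3)C[C@]12CO4 | intermediate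
19 | 2β-alcohol | O=C4[C@](C)(C[C@@H](O)C1)[C@H]2[C@H](CO[Si](c3ccccc3)(c3ccccc3)C(C)(C)C)C3(OCCO3)C[C@]12CO4 | intermediate
20 | 2β-O-TIPS ether | O=C4[C@](C)(C[C@@H](O[Si](C(C)C)(C(C)C)C(C)C)C1)[C@H]2[C@H](CO[Si](c3ccccc3)(c3ccccc3)C(C)(C)C)C3(OCCO3)C[C@]12CO4 | intermediate
21 | C8 ketone | O=C4[C@](C)(C[C@@H](O[Si](C(C)C)(C(C)C)C(C)C)C1)[C@H]2[C@H](CO[Si](c3ccccc3)(c3ccccc3)C(C)(C)C)C(=O)C[C@]12CO4 | intermediate
22 | ethyl 2-(2-methyl-1,3-dioxolan-2-yl)acetate | CCOC(=O)CC1(C)OCCO1 | starting material
23 | 2-(2-methyl-1,3-dioxolan-2-yl)acetaldehyde | O=CCC1(C)OCCO1 | intermediate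
24 | aldol adduct (C9 and C11 epimer mixture) | O=C4[C@](C)(C[C@@H](O[Si](C(C)C)(C(C)C)C(C)C)C1)[C@H]2[C@H](CO[Si](c3ccccc3)(c3ccccc3)C(C)(C)C)C(=O)C(C(O)CC5(C)OCCO5)[C@]12CO4 | intermediate
25 | C11 mesylate of 24 | O=C4[C@](C)(C[C@@H](O[Si](C(C)C)(C(C)C)C(C)C)C1)[C@H]2[C@H](CO[Si](c3ccccc3)(c3ccccc3)C(C)(C)C)C(=O)C(C(OS(C)(=O)=O)CC5(C)OCCO5)[C@]12CO4 | intermediate (not isolated)
26 | 9(11)-alkylidene ketone (E/Z) | O=C4[C@](C)(C[C@@H](O[Si](C(C)C)(C(C)C)C(C)C)C1)[C@H]2[C@H](CO[Si](c3ccccc3)(c3ccccc3)C(C)(C)C)C(=O)C(=CCC5(C)OCCO5)[C@]12CO4 | intermediate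
27 | 9β-H ketone with C11–C14 chain (C13 ketal) | O=C4[C@](C)(C[C@@H](O[Si](C(C)C)(C(C)C)C(C)C)C1)[C@H]2[C@H](CO[Si](c3ccccc3)(c3ccccc3)C(C)(C)C)C(=O)[C@@H](CCC5(C)OCCO5)[C@]12CO4 | intermediate
28 | 8,13-diketone | O=C4[C@](C)(C[C@@H](O[Si](C(C)C)(C(C)C)C(C)C)C1)[C@H]2[C@H](CO[Si](c3ccccc3)(c3ccccc3)C(C)(C)C)C(=O)[C@@H](CCC(C)=O)[C@]12CO4 | intermediate (not isolated)
29 | ring C enone (8(14)-en-13-one, 9β-H) | O=C4[C@](C)(C[C@@H](O[Si](C(C)C)(C(C)C)C(C)C)C1)[C@H]2[C@H](CO[Si](c3ccccc3)(c3ccccc3)C(C)(C)C)C5=CC(=O)CC[C@H]5[C@]12CO4 | intermediate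
30 | 8β-propargyl 13-ketone | O=C4[C@](C)(C[C@@H](O[Si](C(C)C)(C(C)C)C(C)C)C1)[C@H]2[C@H](CO[Si](c3ccccc3)(c3ccccc3)C(C)(C)C)[C@@]5(CC#C)CC(=O)CC[C@H]5[C@]12CO4 | intermediate
31 | tetracyclic 13-hydroxy-16-methylene compound, 2-O-TIPS, 7-O-TBDPS | C=C1C[C@]23C[C@@]1(O)CC[C@H]2[C@]12COC(=O)[C@](C)(C[C@@H](O[Si](C(C)C)(C(C)C)C(C)C)C1)[C@H]2[C@@H]3CO[Si](c1ccccc1)(c1ccccc1)C(C)(C)C | intermediate
32 | 2β,7,13-triol | C=C1C[C@]23C[C@@]1(O)CC[C@H]2[C@]12COC(=O)[C@](C)(C[C@@H](O)C1)[C@H]2[C@@H]3CO | intermediate
33 | 7-aldehyde | C=C1C[C@]23C[C@@]1(O)CC[C@H]2[C@]12COC(=O)[C@](C)(C[C@@H](O)C1)[C@H]2[C@@H]3C=O | intermediate (not isolated)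
34 | target gibberellin: 2β,13-dihydroxy-16-methylene 7-oic acid with the 19,20-δ-lactone (C19 carbonyl, ring oxygen on C20) | C=C1C[C@]23C[C@@]1(O)CC[C@H]2[C@]12COC(=O)[C@](C)(C[C@@H](O)C1)[C@H]2[C@@H]3C(=O)O | target

**Step count.** 24 steps in total; the longest linear sequence is 22 steps (1 → 34); steps 2 and 16 are one-step side branches.

**Steps most likely to fail**

Step 11. The boat transition state has to be reached from a lactone that is trans-fused to ring B, so the sigmatropic shift may be too slow and the ketene acetal may be lost to fragmentation or C-silylation. The fallback builds ring A by enolate alkylation and ring-closing metathesis instead and sets out from 9. BH3·SMe2 should reduce the free acid to the 10β-hydroxymethyl diester F1, and oxidation with the periodinane DMP should give the 10β-aldehyde F2. Wittig methylenation (Ph3P=CH2) then gives the 10β-vinyl diester F3, and LiAlH4 reduces both esters to the 10β-vinyl 19,20-diol F4. TEMPO/PhI(OAc)2 oxidises the less hindered C19 carbinol and closes the cis-fused 10β-vinyl 19,20-lactone F5. LiN(iPr)2 and allyl bromide alkylate C4 on the convex face of this bicycle to give the 4-allyl 10β-vinyl 19,20-lactone F6, with the allyl group cis to the vinyl group. The second-generation Grubbs catalyst (H2IMes)(PCy3)Cl2Ru=CHPh finally closes the C1=C2 bond, and the fallback comes back to the route at 18.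

Step 21. Conjugate delivery of the propargyl group to the fully substituted, flanked C8 may stall or divert to carbonyl addition. The fallback installs ring D from an allyl group and sets out from 29. Hosomi–Sakurai allylation (allyltrimethylsilane, TiCl4, −78 °C) should give the 8β-allyl 13-ketone F7, and ozonolysis with Me2S work-up the 13-keto 16-aldehyde F8. SmI2 pinacol coupling of the C13 ketone with the C16 aldehyde closes ring D as the tetracyclic 13,16-diol F9. DMP oxidation of the secondary alcohol gives the 13-hydroxy 16-ketone F10, and methylenation with Zn/CH2Br2/TiCl4 completes the exocyclic alkene, so the fallback comes back to the route at 31.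

Step 3. Enantioface discrimination and turnover may be poor at C5, which lies next to the quaternary diester carbon. The fallback uses a malonate Michael addition under a different catalyst class and sets out from 2. Dibenzyl methylmalonate adds under the heterobimetallic catalyst LiAl[(R)-1,1'-binaphthalene-2,2'-diolate]2, and the aluminium enolate is trapped at C6 by monomeric formaldehyde, giving the dibenzyl methylmalonate adduct with a 6-hydroxymethyl group F11. t-BuPh2SiCl/imidazole gives the 7-O-TBDPS ether F12, and hydrogenolysis (H2, Pd/C) the malonic acid F13. Warming in toluene removes CO2 to give the 19-monoacid F14, and Me3SiCHN2 in MeOH–toluene forms the methyl ester, so the fallback comes back to the route at 7.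

**Further compounds**

F1 | step 11 | 10β-hydroxymethyl diester from 9 | COC(=O)C(C)[C@H]1[C@H](CO[Si](c2ccccc2)(c2ccccc2)C(C)(C)C)C2(OCCO2)C[C@@]1(CO)C(=O)OC
F2 | step 11 | 10β-aldehyde | COC(=O)C(C)[C@H]1[C@H](CO[Si](c2ccccc2)(c2ccccc2)C(C)(C)C)C2(OCCO2)C[C@@]1(C=O)C(=O)OC
F3 | step 11 | 10β-vinyl diester | COC(=O)C(C)[C@H]1[C@H](CO[Si](c2ccccc2)(c2ccccc2)C(C)(C)C)C2(OCCO2)C[C@@]1(C=C)C(=O)OC
F4 | step 11 | 10β-vinyl 19,20-diol | OCC(C)[C@H]1[C@H](CO[Si](c2ccccc2)(c2ccccc2)C(C)(C)C)C2(OCCO2)C[C@@]1(C=C)CO
F5 | step 11 | 10β-vinyl 19,20-lactone (C4 epimers) | O=C4C(C)[C@H]2[C@H](CO[Si](c3ccccc3)(c3ccccc3)C(C)(C)C)C3(OCCO3)C[C@@]2(C=C)CO4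
F6 | step 11 | 4-allyl 10β-vinyl 19,20-lactone | O=C4[C@](C)(CC=C)[C@H]2[C@H](CO[Si](c3ccccc3)(c3ccccc3)C(C)(C)C)C3(OCCO3)C[C@@]2(C=C)CO4
F7 | step 21 | 8β-allyl 13-ketone | O=C4[C@](C)(C[C@@H](O[Si](C(C)C)(C(C)C)C(C)C)C1)[C@H]2[C@H](CO[Si](c3ccccc3)(c3ccccc3)C(C)(C)C)[C@@]5(CC=C)CC(=O)CC[C@H]5[C@]12CO4
F8 | step 21 | 13-keto 16-aldehyde | O=C4[C@](C)(C[C@@H](O[Si](C(C)C)(C(C)C)C(C)C)C1)[C@H]2[C@H](CO[Si](c3ccccc3)(c3ccccc3)C(C)(C)C)[C@@]5(CC=O)CC(=O)CC[C@H]5[C@]12CO4
F9 | step 21 | tetracyclic 13,16-diol (C16 epimers) | OC1C[C@]23C[C@@]1(O)CC[C@H]2[C@]12COC(=O)[C@](C)(C[C@@H](O[Si](C(C)C)(C(C)C)C(C)C)C1)[C@H]2[C@@H]3CO[Si](c1ccccc1)(c1ccccc1)C(C)(C)C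
F10 | step 21 | 13-hydroxy 16-ketone | O=C1C[C@]23C[C@@]1(O)CC[C@H]2[C@]12COC(=O)[C@](C)(C[C@@H](O[Si](C(C)C)(C(C)C)C(C)C)C1)[C@H]2[C@@H]3CO[Si](c1ccccc1)(c1ccccc1)C(C)(C)C
F11 | step 3 | dibenzyl methylmalonate adduct with 6-hydroxymethyl group | O=C(OCc1ccccc1)C(C)(C(=O)OCc1ccccc1)[C@H]1[C@H](CO)C(=O)CC1(C(=O)OC)C(=O)OC
F12 | step 3 | 7-O-TBDPS ether of F11 | O=C(OCc1ccccc1)C(C)(C(=O)OCc1ccccc1)[C@H]1[C@H](CO[Si](c2ccccc2)(c2ccccc2)C(C)(C)C)C(=O)CC1(C(=O)OC)C(=O)OC
F13 | step 3 | malonic acid | OC(=O)C(C)(C(=O)O)[C@H]1[C@H](CO[Si](c2ccccc2)(c2ccccc2)C(C)(C)C)C(=O)CC1(C(=O)OC)C(=O)OC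
F14 | step 3 | 19-monoacid (C4 epimers) | OC(=O)C(C)[C@H]1[C@H](CO[Si](c2ccccc2)(c2ccccc2)C(C)(C)C)C(=O)CC1(C(=O)OC)C(=O)OC
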